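Ring B of the chromene is a 5-acylresorcinol: oxygen on C7 and C8a, the aroyl carbon on C5, and the pyran ring fused through C4a, beside the acyl group, not through C8. This is the aldol fold of a 2,4,6-trione chain, so everything rests on disconnecting C4a–C5. In one operation the key step opens a γ-pyrone with hydroxide and recloses it through carbon. This gives the complete 4-prenyl-5-aroylresorcinol with the prenyl group already at C4a, where direct chromenylation would not put it. Its precursor is a 4-pyranone bearing the ring A aroyl group at C2 and a 4-methylpent-3-enyl chain at C6, assembled from a diketone dianion and an arylglyoxylate.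

Key step: step 6

Remark: the open-chain polyketones are drawn as keto forms although they are largely enolised; the tetraone chain has eleven carbons (10-methylundec-9-ene), which places exactly a prenyl group on C4a, and the locants C1 to C7 used below refer to that chain.

Step 1
Reactants: 1 1,3,5-trimethoxybenzene; 2 ethyl chlorooxoacetate
Product: 3 ethyl 2-oxo-2-(2,4,6-trimethoxyphenyl)acetate
Conditions: TiCl4 (1.1 equiv), CH2Cl2, −20 to 0 °C; ice-water
Reagents that add atoms: none
Why: Friedel–Crafts acylation in which the three free ring positions are equivalent, the acid chloride end of 2 reacts far faster than its ester end, the first acyl group deactivates the ring against a second one, and TiCl4 at or below 0 °C is too mild to cleave the ortho methyl ethers.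

Step 2
Reactants: 4 acetylacetone; 5 prenyl bromide
Product: 7 8-methylnon-7-ene-2,4-dione, via dilithio acetylacetone dianion 6 (not isolated)
Conditions: LiN(iPr)2 (2.05 equiv), THF, −78 to 0 °C; then 5 (0.95 equiv), 0 °C to rt; 1 M HCl
Reagents that add atoms: none
Why: γ-Alkylation of a 1,3-diketone dianion, in which the terminal carbanion created by the second deprotonation is much more basic and nucleophilic than the delocalised central one, so the primary allylic bromide is displaced by SN2 at the methyl carbon only.

Step 3
Reactants: 7 8-methylnon-7-ene-2,4-dione; 3 ethyl 2-oxo-2-(2,4,6-trimethoxyphenyl)acetate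
Product: 9 10-methyl-1-(2,4,6-trimethoxyphenyl)undec-9-ene-1,2,4,6-tetraone, via dilithio diketone dianion 8 (not isolated)
Conditions: 7 (2.2 equiv), LiN(iPr)2 (4.3 equiv), THF, −78 to 0 °C; then 3 (1.0 equiv), −78 to 0 °C; cold 1 M HCl to pH 4
Reagents that add atoms: none
Why: Crossed Claisen condensation (acylation of a 1,3-diketone dianion by a non-enolisable ester), in which the kinetic second deprotonation of 7 occurs at the methyl rather than the methylene terminus, the ester carbonyl of 3 is the accessible electrophile because the aryl ketone is flanked by two ortho methoxy groups and behaves as a vinylogous carbonate, an aldolate formed at that ketone can revert on warming whereas loss of ethoxide followed by deprotonation of 9 by the second equivalent of 8 cannot, and keeping the amide base just below two equivalents per diketone leaves no free amide to reduce or attack 3.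

Step 4
Reactants: 9 10-methyl-1-(2,4,6-trimethoxyphenyl)undec-9-ene-1,2,4,6-tetraone
Product: 10 6-(4-methylpent-3-en-1-yl)-2-(2,4,6-trimethoxybenzoyl)-4H-pyran-4-one
Conditions: TsOH·H2O (5 mol %), 4 Å MS, toluene, 50 °C
Reagents that add atoms: none
Why: Acid-catalysed cyclodehydration of a 1,3,5-triketone to a γ-pyrone, in which the enol oxygen on C6 adds to the most electrophilic carbonyl (C2) and loss of water gives the cross-conjugated ring, while the competing five-membered hemiketal at the aryl ketone cannot dehydrate and simply reverts, and a few mol % of sulfonic acid in warm toluene should leave the trisubstituted alkene unprotonated.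

Step 5
Reactants: 10 6-(4-methylpent-3-en-1-yl)-2-(2,4,6-trimethoxybenzoyl)-4H-pyran-4-one
Product: 11 2-(2-hydroxy-4,6-dimethoxybenzoyl)-6-(4-methylpent-3-en-1-yl)-4H-pyran-4-one
Conditions: BCl3 (2.5 equiv), CH2Cl2, −78 to −20 °C; ice-water
Reagents that add atoms: none
Why: Chelation-controlled cleavage of an aryl methyl ether, in which the basic pyranone carbonyl first ties up one equivalent, BCl3 then bridges the aryl ketone oxygen and an ortho methoxy oxygen in a six-membered chelate and chloride removes that methyl group by SN2, the two ortho ethers being equivalent and the para ether out of reach, while the remote alkene has no neighbouring phenol to cyclise onto and is inert to BCl3 at this temperature.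

Step 6
Reactants: 11 2-(2-hydroxy-4,6-dimethoxybenzoyl)-6-(4-methylpent-3-en-1-yl)-4H-pyran-4-one
Product: 14 [3,5-dihydroxy-2-(3-methylbut-2-en-1-yl)phenyl](2-hydroxy-4,6-dimethoxyphenyl)methanone, via open-chain tetraone 12 (not isolated), via cyclic aldol 13 (not isolated)
Conditions: KOH (2 M aq, 6 equiv), degassed THF–H2O, Ar, rt to 45 °C; then 1 M HCl, 0 °C, to pH 5
Reagents that add atoms: water, O
Why: Proposed new method: hydroxide adds in conjugate fashion to pyranone C2, the ring carbon activated by both the ring carbonyl and the aroyl group, and retro-oxa-Michael cleavage of the O1–C2 bond takes up one molecule of water and releases the enolised tetraone 12 (addition at C6 would lead to the same chain). The enolate of the C6 ketone then attacks the C2 carbonyl through the side-chain methylene C7 in a 6-(enolendo)-exo-trig aldol addition to give 13, and loss of the oxygen on C2 as water with enolisation of the C4 and C6 ketones closes ring B as the resorcinol, so that the step is a net isomerisation in which a ring oxygen is replaced by a carbon as ring member. The closest known reaction type is the alkali-induced conversion of 2,6-dimethyl-4-pyranone through heptane-2,4,6-trione into orcinol, backed by the biomimetic aldol aromatisation of 3,5,7-triketo chains, but no 4-pyranone with a 2-aroyl group has been carried through it. No stereocentre has to be controlled, because the two in 13 disappear on aromatisation. The selectivity needed is C7-to-C2 bond formation ahead of retro-Claisen scission and of attack on the aryl ketone: C7 and C2 are the only carbon pair that gives a six-membered carbocycle, C2 is the more electrophilic half of the 1,2-diketone, and the aryl ketone is shielded by two ortho substituents and electronically switched off by the ring A phenoxide. All oxygen additions at C2, whether by hydroxide or by the ring A phenoxide to a five-membered hemiketal, are reversible whereas aromatisation is not, and chain that has not closed should revert to 11 on acidification and can be resubmitted.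

Step 7
Reactants: 14 [3,5-dihydroxy-2-(3-methylbut-2-en-1-yl)phenyl](2-hydroxy-4,6-dimethoxyphenyl)methanone
Product: 16 (7-hydroxy-2,2-dimethyl-2H-chromen-5-yl)(2-hydroxy-4,6-dimethoxyphenyl)methanone, via ortho-quinone methide 15 (not isolated)
Conditions: DDQ (1.1 equiv), dry toluene, 80 °C
Reagents that add atoms: none
Why: Oxidative cyclisation of an ortho-prenylphenol, in which DDQ abstracts hydride from the benzylic CH2 activated by an ortho and a para hydroxyl, the resulting ortho-quinone methide 15 closes by oxa-6π electrocyclisation, only one hydroxyl lies ortho to the prenyl group so a single chromene can form, the ring enforces the cis C3–C4 alkene, and no stereocentre is created.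

Compound list
1 | 1,3,5-trimethoxybenzene | COc1cc(OC)cc(OC)c1 | starting material
2 | ethyl chlorooxoacetate | CCOC(=O)C(=O)Cl | starting material
3 | ethyl 2-oxo-2-(2,4,6-trimethoxyphenyl)acetate | CCOC(=O)C(=O)c1c(OC)cc(OC)cc1OC | intermediate
4 | acetylacetone | CC(=O)CC(C)=O | starting material
5 | prenyl bromide (1-bromo-3-methylbut-2-ene) | CC(C)=CCBr | starting material
6 | dilithium 1,3-dianion of acetylacetone (not isolated) | [Li+].[Li+].[CH2-]C(=O)[CH-]C(C)=O | intermediate
7 | 8-methylnon-7-ene-2,4-dione | CC(=O)CC(=O)CCC=C(C)C | intermediate
8 | dilithium 1,3-dianion of 8-methylnon-7-ene-2,4-dione, carbanion at the methyl terminus (not isolated) | [Li+].[Li+].[CH2-]C(=O)[CH-]C(=O)CCC=C(C)C | intermediate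
9 | 10-methyl-1-(2,4,6-trimethoxyphenyl)undec-9-ene-1,2,4,6-tetraone | COc1cc(OC)c(C(=O)C(=O)CC(=O)CC(=O)CCC=C(C)C)c(OC)c1 | intermediate
10 | 6-(4-methylpent-3-en-1-yl)-2-(2,4,6-trimethoxybenzoyl)-4H-pyran-4-one | COc1cc(OC)c(C(=O)C2=CC(=O)C=C(CCC=C(C)C)O2)c(OC)c1 | intermediate
11 | 2-(2-hydroxy-4,6-dimethoxybenzoyl)-6-(4-methylpent-3-en-1-yl)-4H-pyran-4-one | COc1cc(O)c(C(=O)C2=CC(=O)C=C(CCC=C(C)C)O2)c(OC)c1 | intermediate
12 | 1-(2-hydroxy-4,6-dimethoxyphenyl)-10-methylundec-9-ene-1,2,4,6-tetraone (not isolated) | COc1cc(O)c(C(=O)C(=O)CC(=O)CC(=O)CCC=C(C)C)c(OC)c1 | intermediate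
13 | 5-hydroxy-5-(2-hydroxy-4,6-dimethoxybenzoyl)-4-(3-methylbut-2-en-1-yl)cyclohexane-1,3-dione (not isolated; diastereomer mixture, both centres lost on aromatisation) | COc1cc(O)c(C(=O)C2(O)CC(=O)CC(=O)C2CC=C(C)C)c(OC)c1 | intermediate
14 | [3,5-dihydroxy-2-(3-methylbut-2-en-1-yl)phenyl](2-hydroxy-4,6-dimethoxyphenyl)methanone | COc1cc(O)c(C(=O)c2cc(O)cc(O)c2CC=C(C)C)c(OC)c1 | intermediate
15 | (6Z)-3-hydroxy-5-(2-hydroxy-4,6-dimethoxybenzoyl)-6-(3-methylbut-2-en-1-ylidene)cyclohexa-2,4-dien-1-one (not isolated) | CC(C)=C/C=C1\C(=O)C=C(O)C=C1C(=O)c2c(O)cc(OC)cc2OC | intermediate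
16 | (7-hydroxy-2,2-dimethyl-2H-chromen-5-yl)(2-hydroxy-4,6-dimethoxyphenyl)methanone (CNP0142929.0, achiral) | COc1cc(O)c(C(=O)c2cc(O)cc3c2C=CC(C)(C)O3)c(OC)c1 | target

Total step count: 7
Longest linear sequence: 6 steps (step 1 or step 2, then steps 3 to 7)

Steps most likely to fail

**Step 6 (ring transformation).**
- Risk: hydroxide may fragment the opened chain by retro-Claisen scission, or intermolecular condensation may outrun the slow closure from C7 to C2.
- Fallback (known chemistry): ring B is taken from a bought arene instead of being built. The fallback sets out from 1 and comes back at 14.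
- Commercial 3,5-bis(benzyloxy)benzaldehyde is brominated with NBS in MeCN at the position ortho to the formyl group and para to an ether oxygen. This gives 3,5-bis(benzyloxy)-2-bromobenzaldehyde F1.
- Compound 1 is lithiated between two methoxy groups (n-BuLi, TMEDA, THF, 0 °C) to 2,4,6-trimethoxyphenyllithium F2.
- F2 adds to F1 at −78 °C to give racemic [3,5-bis(benzyloxy)-2-bromophenyl](2,4,6-trimethoxyphenyl)methanol F3.
- Dess–Martin periodinane buffered with NaHCO3 oxidises F3 to [3,5-bis(benzyloxy)-2-bromophenyl](2,4,6-trimethoxyphenyl)methanone F4.
- BCl3 with pentamethylbenzene as cation trap (CH2Cl2, −78 to 0 °C) removes both benzyl ethers and, by chelation, one ortho methyl ether of ring A. This gives (2-bromo-3,5-dihydroxyphenyl)(2-hydroxy-4,6-dimethoxyphenyl)methanone F5 while no prenyl group is yet present.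
- Stille coupling of F5 with tributyl(3-methylbut-2-en-1-yl)stannane (Pd(PPh3)4, LiCl, DMF, 90 °C) places the prenyl group on the brominated carbon and gives 14. It is run without base so that the ring A phenol does not displace the bromide.

**Step 3 (Claisen condensation).**
- Risk: the dianion may add to the ketone carbonyl of the keto ester instead of the ester carbonyl, or the acidic product may quench the dianion by proton transfer.
- Fallback: aldol addition followed by oxidation replaces the acylation. It sets out from 7 (as its dianion 8) and comes back at 9.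
- Commercial 2',4',6'-trimethoxyacetophenone is oxidised with SeO2 (dioxane–water, reflux, Riley oxidation) and the hydrate is dried azeotropically. This gives 2-oxo-2-(2,4,6-trimethoxyphenyl)acetaldehyde F6.
- At −78 °C the terminal carbon of 8 adds to the aldehyde carbonyl, which is far more reactive than the hindered aryl ketone. The product is racemic 2-hydroxy-10-methyl-1-(2,4,6-trimethoxyphenyl)undec-9-ene-1,4,6-trione F7.
- The alkoxide formed carries no new acidic C–H site, so one equivalent of dianion should suffice.
- Dess–Martin periodinane (1.1 equiv, CH2Cl2, 0 °C) oxidises the acyloin alcohol of F7 to the 1,2-diketone 9.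

**Step 7 (DDQ chromene closure).**
- Risk: the electron-rich triphenol may be over-oxidised, or hydride abstraction next to the electron-withdrawing aroyl group may be sluggish.
- Fallback: selenoetherification and selenoxide elimination replace the dehydrogenation. It sets out from 14 and comes back at 16.
- PhSeCl (CH2Cl2, −78 °C) activates the prenyl alkene and the ortho hydroxyl captures the tertiary carbon in a 6-endo closure. This gives racemic [7-hydroxy-2,2-dimethyl-3-(phenylselanyl)chroman-5-yl](2-hydroxy-4,6-dimethoxyphenyl)methanone F8.
- H2O2 (THF, 0 °C to rt) oxidises F8 to the selenoxide [7-hydroxy-2,2-dimethyl-3-(phenylseleninyl)chroman-5-yl](2-hydroxy-4,6-dimethoxyphenyl)methanone F9.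
- The only β-hydrogens of F9 are on C4, so syn elimination can only give the C3–C4 alkene of 16.

Further compounds
F1 | step 6 | 3,5-bis(benzyloxy)-2-bromobenzaldehyde | O=Cc1cc(OCc2ccccc2)cc(OCc2ccccc2)c1Br
F2 | step 6 | 2,4,6-trimethoxyphenyllithium | [Li]c1c(OC)cc(OC)cc1OC
F3 | step 6 | [3,5-bis(benzyloxy)-2-bromophenyl](2,4,6-trimethoxyphenyl)methanol (racemic) | COc1cc(OC)c(C(O)c2cc(OCc3ccccc3)cc(OCc3ccccc3)c2Br)c(OC)c1
F4 | step 6 | [3,5-bis(benzyloxy)-2-bromophenyl](2,4,6-trimethoxyphenyl)methanone | COc1cc(OC)c(C(=O)c2cc(OCc3ccccc3)cc(OCc3ccccc3)c2Br)c(OC)c1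
F5 | step 6 | (2-bromo-3,5-dihydroxyphenyl)(2-hydroxy-4,6-dimethoxyphenyl)methanone | COc1cc(O)c(C(=O)c2cc(O)cc(O)c2Br)c(OC)c1
F6 | step 3 | 2-oxo-2-(2,4,6-trimethoxyphenyl)acetaldehyde | COc1cc(OC)c(C(=O)C=O)c(OC)c1
F7 | step 3 | 2-hydroxy-10-methyl-1-(2,4,6-trimethoxyphenyl)undec-9-ene-1,4,6-trione (racemic) | COc1cc(OC)c(C(=O)C(O)CC(=O)CC(=O)CCC=C(C)C)c(OC)c1
F8 | step 7 | [7-hydroxy-2,2-dimethyl-3-(phenylselanyl)chroman-5-yl](2-hydroxy-4,6-dimethoxyphenyl)methanone (racemic) | COc1cc(O)c(C(=O)c2cc(O)cc3c2CC([Se]c2ccccc2)C(C)(C)O3)c(OC)c1
F9 | step 7 | [7-hydroxy-2,2-dimethyl-3-(phenylseleninyl)chroman-5-yl](2-hydroxy-4,6-dimethoxyphenyl)methanone (stereoisomer mixture) | COc1cc(O)c(C(=O)c2cc(O)cc3c2CC([Se](=O)c2ccccc2)C(C)(C)O3)c(OC)c1
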